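**Strategy**

Numbering the central arene C1 (OMe), C3 (OH), C4 (4-hydroxybenzyl), C5 (2-arylethyl), its meta C1/C3 dioxygenation beside two neighbouring carbon arms marks it as an aromatised 4,5-disubstituted cyclohexane-1,3-dione. Everything rests on cutting C4–C5 and C2–C3: in one pot a benzylmalonate adds conjugately to a methyl enone (C4–C5) and the methyl-ketone enolate then attacks one ester (C2–C3), closing the carbocycle with both arms and both oxygens placed. The precursors are dimethyl 2-[4-(benzyloxy)benzyl]malonate 3 and (E)-enone 9, whose ortho-phenol is benzylated because a free phenol would cyclise onto the enone as a chroman. Decarboxylation, enol etherification at the unhindered carbonyl and Pd-mediated aromatisation/debenzylation complete the target.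

Key step: step 5

Assumption: the target contains no stereocentre and no other stereogenic element, so no enantiocontrol is needed. The sp3 stereocentres that appear in 10–14 are carried as racemic diastereomer mixtures and disappear on aromatisation.

**Route**

Step 1
Reactants: 1 dimethyl malonate; 2 4-(benzyloxy)benzyl chloride
Product: 3 dimethyl 2-[4-(benzyloxy)benzyl]malonate
Conditions: 1 (2.5 equiv), NaH (1.1 equiv), THF, 0 °C; then 2, Bu4NI (cat.), rt to 50 °C
Reagents that add atoms: none
Why: Malonic ester alkylation (SN2) of the sodiomalonate with a reactive benzylic chloride, in which the excess of 1 should suppress dialkylation and the aprotic medium avoids solvolysis of the 4-alkoxybenzyl chloride.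

Step 2
Reactants: 4 dihydrocoumarin
Product: 6 methyl 3-[2-(benzyloxy)phenyl]propanoate, via methyl 3-(2-hydroxyphenyl)propanoate 5 (not isolated)
Conditions: K2CO3 (2 equiv), MeOH, rt; then BnBr (1.3 equiv), reflux
Reagents that add atoms: methanol, SMILES CO; benzyl bromide, SMILES BrCc1ccccc1
Why: Methanolysis of the aryl lactone (transesterification) should release the phenoxide, which is trapped by Williamson etherification, while methanol as solvent keeps the ester as the methyl ester.

Step 3
Reactants: 6 methyl 3-[2-(benzyloxy)phenyl]propanoate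
Product: 7 3-[2-(benzyloxy)phenyl]propanal
Conditions: DIBAL-H (1.05 equiv), CH2Cl2, −78 °C; MeOH quench, aq. Rochelle salt
Reagents that add atoms: none
Why: Partial ester reduction with DIBAL-H at low temperature should stop at the aluminium hemiacetal, which collapses to the aldehyde only on work-up.

Step 4
Reactants: 7 3-[2-(benzyloxy)phenyl]propanal; 8 1-(triphenylphosphoranylidene)propan-2-one
Product: 9 (E)-6-[2-(benzyloxy)phenyl]hex-3-en-2-one
Conditions: 8 (1.2 equiv), CH2Cl2, rt to 40 °C
Reagents that add atoms: none
Why: Wittig olefination with a stabilised ylide should give the (E)-enone, and the benzyl ether keeps the ortho-oxygen from adding to the new enone.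

Step 5
Reactants: 3 dimethyl 2-[4-(benzyloxy)benzyl]malonate; 9 (E)-6-[2-(benzyloxy)phenyl]hex-3-en-2-one
Product: 11 methyl 1-[4-(benzyloxy)benzyl]-6-{2-[2-(benzyloxy)phenyl]ethyl}-2,4-dioxocyclohexane-1-carboxylate (racemic diastereomer mixture), via open-chain Michael adduct 10 (not isolated)
Conditions: NaOMe (1.1 equiv), MeOH, 3, rt; slow addition of 9; reflux; then 1 M HCl, 0 °C
Reagents that add atoms: none
Why: Methoxide deprotonates 3, the soft malonate anion adds 1,4 to 9 to give adduct 10 (C4–C5), and the methyl-ketone enolate of 10 then acylates on one ester carbonyl with loss of methoxide (C2–C3), the resulting 1,3-dione being deprotonated at once. The closest known reaction is the Michael–Claisen (dimedone-type) annulation of malonates, 2-alkylmalonates included, with alkylidene acetones. The ring closes 6-exo-trig, the enolate carbon attacking an ester C=O that lies outside the forming ring. C4 (quaternary) and C5 arise without control as a racemic diastereomer mixture, which is harmless because the ester on C4 is removed in step 6 and both centres become sp2 in step 8. The step needs 1,4- over 1,2-addition and closure through the methyl rather than the internal methylene enolate: the stabilised anion and the reversibility of the earlier equilibria should secure the first, and the second is enforced because methylene attack would give a four-membered ring. Irreversible formation of the dione enolate is the sink that should offset crowding at the new quaternary carbon and the retro-Michael pathway.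

Step 6
Reactants: 11 methyl 1-[4-(benzyloxy)benzyl]-6-{2-[2-(benzyloxy)phenyl]ethyl}-2,4-dioxocyclohexane-1-carboxylate
Product: 13 4-[4-(benzyloxy)benzyl]-5-{2-[2-(benzyloxy)phenyl]ethyl}cyclohexane-1,3-dione (racemic diastereomer mixture), via β-keto acid 12 (not isolated)
Conditions: aq. KOH, MeOH, reflux; then 2 M HCl to pH 1–2, 60–70 °C
Reagents that add atoms: none
Why: Saponification should be clean because the dione is held as its enolate, which blocks retro-Claisen opening, and the β-keto acid loses CO2 on acidification and gentle warming, conditions the aryl benzyl ethers tolerate.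

Step 7
Reactants: 13 4-[4-(benzyloxy)benzyl]-5-{2-[2-(benzyloxy)phenyl]ethyl}cyclohexane-1,3-dione
Product: 14 6-[4-(benzyloxy)benzyl]-5-{2-[2-(benzyloxy)phenyl]ethyl}-3-methoxycyclohex-2-en-1-one (racemic diastereomer mixture)
Conditions: TsOH·H2O (cat.), MeOH, 3 Å MS, reflux
Reagents that add atoms: methanol, SMILES CO
Why: Acid-catalysed enol etherification of a 1,3-dione is reversible and should favour methanol attack at the C1 carbonyl, which sits between two methylenes, over the C3 carbonyl next to the branched C4, with the minor enol ether separable and open to re-equilibration.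

Step 8
Reactants: 14 6-[4-(benzyloxy)benzyl]-5-{2-[2-(benzyloxy)phenyl]ethyl}-3-methoxycyclohex-2-en-1-one
Product: 16 2-(4-hydroxybenzyl)-3-[2-(2-hydroxyphenyl)ethyl]-5-methoxyphenol, via dibenzyl phenol 15 (not isolated)
Conditions: 10% Pd/C, mesitylene, reflux, N2 sweep; then cool, EtOH, H2 (1 atm), rt
Reagents that add atoms: none
Why: Pd-catalysed dehydrogenation across C4–C5 (the known aromatisation of 3-alkoxycyclohexenones to resorcinol monoethers) gives a dienone that tautomerises irreversibly to the phenol, and hydrogenolysis over the same catalyst then removes both benzyl ethers, any benzyl group already lost by transfer hydrogenolysis in the hot stage converging on the same product.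

**Compound list**

1 | dimethyl malonate | COC(=O)CC(=O)OC | starting material
2 | 4-(benzyloxy)benzyl chloride | ClCc1ccc(OCc2ccccc2)cc1 | starting material
3 | dimethyl 2-[4-(benzyloxy)benzyl]malonate | COC(=O)C(Cc1ccc(OCc2ccccc2)cc1)C(=O)OC | intermediate
4 | dihydrocoumarin (chroman-2-one) | O=C1CCc2ccccc2O1 | starting material
5 | methyl 3-(2-hydroxyphenyl)propanoate (present as its potassium phenoxide, not isolated) | COC(=O)CCc1ccccc1O | intermediate
6 | methyl 3-[2-(benzyloxy)phenyl]propanoate | COC(=O)CCc1ccccc1OCc1ccccc1 | intermediate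
7 | 3-[2-(benzyloxy)phenyl]propanal | O=CCCc1ccccc1OCc1ccccc1 | intermediate
8 | 1-(triphenylphosphoranylidene)propan-2-one | CC(=O)C=P(c1ccccc1)(c1ccccc1)c1ccccc1 | starting material
9 | (E)-6-[2-(benzyloxy)phenyl]hex-3-en-2-one | CC(=O)/C=C/CCc1ccccc1OCc1ccccc1 | intermediate
10 | dimethyl 2-[4-(benzyloxy)benzyl]-2-{1-[2-(benzyloxy)phenyl]-5-oxohexan-3-yl}malonate (racemic, not isolated) | COC(=O)C(Cc1ccc(OCc2ccccc2)cc1)(C(=O)OC)C(CCc1ccccc1OCc1ccccc1)CC(C)=O | intermediate
11 | methyl 1-[4-(benzyloxy)benzyl]-6-{2-[2-(benzyloxy)phenyl]ethyl}-2,4-dioxocyclohexane-1-carboxylate (largely enolised, racemic diastereomer mixture) | COC(=O)C1(Cc2ccc(OCc3ccccc3)cc2)C(=O)CC(=O)CC1CCc1ccccc1OCc1ccccc1 | intermediate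
12 | 1-[4-(benzyloxy)benzyl]-6-{2-[2-(benzyloxy)phenyl]ethyl}-2,4-dioxocyclohexane-1-carboxylic acid (racemic diastereomer mixture, not isolated) | OC(=O)C1(Cc2ccc(OCc3ccccc3)cc2)C(=O)CC(=O)CC1CCc1ccccc1OCc1ccccc1 | intermediate
13 | 4-[4-(benzyloxy)benzyl]-5-{2-[2-(benzyloxy)phenyl]ethyl}cyclohexane-1,3-dione (racemic diastereomer mixture) | O=C1CC(=O)C(Cc2ccc(OCc3ccccc3)cc2)C(CCc2ccccc2OCc2ccccc2)C1 | intermediate
14 | 6-[4-(benzyloxy)benzyl]-5-{2-[2-(benzyloxy)phenyl]ethyl}-3-methoxycyclohex-2-en-1-one (racemic diastereomer mixture) | COC1=CC(=O)C(Cc2ccc(OCc3ccccc3)cc2)C(CCc2ccccc2OCc2ccccc2)C1 | intermediate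
15 | 2-[4-(benzyloxy)benzyl]-3-{2-[2-(benzyloxy)phenyl]ethyl}-5-methoxyphenol (not isolated) | COc1cc(O)c(Cc2ccc(OCc3ccccc3)cc2)c(CCc2ccccc2OCc2ccccc2)c1 | intermediate
16 | 2-(4-hydroxybenzyl)-3-[2-(2-hydroxyphenyl)ethyl]-5-methoxyphenol (achiral) | COc1cc(O)c(Cc2ccc(O)cc2)c(CCc2ccccc2O)c1 | target

**Step count and risks**

Total step count: 8. Longest linear sequence: 7 (steps 2–8, from dihydrocoumarin).

Steps most likely to fail:

Step 5. Conjugate addition of the α-substituted malonate may be slow and reversible, so that the enone is consumed by self-condensation or methoxide addition before the cyclisation sink is reached. The fallback sets out from 9 and 1 and returns at 11; it builds the quaternary carbon by alkylation instead of conjugate addition. Enone 9 should take up unsubstituted dimethyl malonate 1 under catalytic base (DBU cat., THF, rt) to give dimethyl 2-{1-[2-(benzyloxy)phenyl]-5-oxohexan-3-yl}malonate F1. Its malonate C–H is then benzylated with 2 (NaH, DMF, 0 °C) to give 10, this time isolated. Kinetic deprotonation of the methyl ketone (LiHMDS, THF, −78 to 0 °C) should close the ring to 11 without opening the retro-Michael pathway.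

Step 7. Discrimination between the two carbonyls may be poor, so that both enol ethers form. The fallback sets out from 9 and 1 and returns at 14; it attaches the benzyl arm after the enol ether, on a dione whose carbonyls are equivalent. The ordinary Michael–Claisen annulation of 9 with 1 (NaOMe, MeOH, reflux, passing through the adduct F1) should give methyl 6-{2-[2-(benzyloxy)phenyl]ethyl}-2,4-dioxocyclohexane-1-carboxylate F2. Saponification (aq. KOH, reflux) and acidification give 6-{2-[2-(benzyloxy)phenyl]ethyl}-2,4-dioxocyclohexane-1-carboxylic acid F3, which decarboxylates on warming to 5-{2-[2-(benzyloxy)phenyl]ethyl}cyclohexane-1,3-dione F4. MeOH/TsOH can then give only one enol ether, 5-{2-[2-(benzyloxy)phenyl]ethyl}-3-methoxycyclohex-2-en-1-one F5. Stork–Danheiser α′-alkylation (LDA, THF, −78 °C; then 2, DMPU, Bu4NI cat.) places the benzyl group on the carbon between the ketone and the arylethyl-bearing carbon, which is 14.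

Step 8. Heterogeneous dehydrogenation at high temperature may stall or disproportionate on a substrate whose two reacting C–H bonds are both tertiary. The fallback sets out from 14 and returns at 15; it replaces the catalytic dehydrogenation by enolate selenenylation and selenoxide elimination. Kinetic α′-deprotonation (LDA, THF, −78 °C) and trapping with PhSeBr should give 6-[4-(benzyloxy)benzyl]-5-{2-[2-(benzyloxy)phenyl]ethyl}-3-methoxy-6-(phenylselanyl)cyclohex-2-en-1-one F6. Oxidation (H2O2, pyridine, CH2Cl2, 0 °C) gives the corresponding selenoxide F7, whose syn-elimination and tautomerisation give phenol 15. Compound 15 is then isolated and debenzylated with H2 and Pd/C at rt, as in the second stage of step 8.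

**Further compounds**

F1 | step 5 | dimethyl 2-{1-[2-(benzyloxy)phenyl]-5-oxohexan-3-yl}malonate | COC(=O)C(C(=O)OC)C(CCc1ccccc1OCc1ccccc1)CC(C)=O
F2 | step 7 | methyl 6-{2-[2-(benzyloxy)phenyl]ethyl}-2,4-dioxocyclohexane-1-carboxylate | COC(=O)C1C(=O)CC(=O)CC1CCc1ccccc1OCc1ccccc1
F3 | step 7 | 6-{2-[2-(benzyloxy)phenyl]ethyl}-2,4-dioxocyclohexane-1-carboxylic acid | OC(=O)C1C(=O)CC(=O)CC1CCc1ccccc1OCc1ccccc1
F4 | step 7 | 5-{2-[2-(benzyloxy)phenyl]ethyl}cyclohexane-1,3-dione | O=C1CC(=O)CC(CCc2ccccc2OCc2ccccc2)C1
F5 | step 7 | 5-{2-[2-(benzyloxy)phenyl]ethyl}-3-methoxycyclohex-2-en-1-one | COC1=CC(=O)CC(CCc2ccccc2OCc2ccccc2)C1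
F6 | step 8 | 6-[4-(benzyloxy)benzyl]-5-{2-[2-(benzyloxy)phenyl]ethyl}-3-methoxy-6-(phenylselanyl)cyclohex-2-en-1-one | COC1=CC(=O)C(Cc2ccc(OCc3ccccc3)cc2)([Se]c2ccccc2)C(CCc2ccccc2OCc2ccccc2)C1
F7 | step 8 | 6-[4-(benzyloxy)benzyl]-5-{2-[2-(benzyloxy)phenyl]ethyl}-3-methoxy-6-(phenylseleninyl)cyclohex-2-en-1-one | COC1=CC(=O)C(Cc2ccc(OCc3ccccc3)cc2)([Se](=O)c2ccccc2)C(CCc2ccccc2OCc2ccccc2)C1
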